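Assumption: prostanoid numbering (C1 = ester carbon … C20) is used for every intermediate, and furylcarbinol 9 is carried as both C8 epimers, because C8 becomes planar in step 6.

## The problem

Target 25 is a chlorinated prostanoid: a 2-chloro-4-hydroxycyclopent-2-enone (C8–C12) that carries at C12 a tertiary hydroxyl and a (2Z,5Z)-octa-2,5-dienyl chain (C13–C20), and at C8 the C1–C7 chain with three contiguous acetoxy stereocentres and a methyl ester. Chain and ring meet at C7–C8, so either a finished ring is joined to C7 by an aldol reaction, which creates C7 and C8 together late, or the ring is grown on C8 of a chain in which C7 already exists; the second course is taken. Of the five stereocentres, C5, C6 and C7 are an all-syn triol that can be made as one unit. C8 is α to the C9 ketone and settles trans to the C13 chain, so it follows C12, whereas C12 is quaternary and must be set from C8, which in turn must be set from C7. The C7 acetate is β to the C9 ketone and is lost by E1cB elimination even with weak base; the skipped Z,Z-diene tolerates neither electrophilic halogen nor strong base nor unpoisoned hydrogenation; the tertiary allylic C12 alcohol is sensitive to strong acid. The ketone should therefore appear late, chlorine should enter as chloride, and the diene should come from a diyne. The feature that makes the key step possible is the C1–C5 segment: an ester carbon (C1), three methylenes (C2–C4) and an oxygen-bearing stereocentre (C5), which is what oxygen insertion between the carbonyl carbon and the substituted α-carbon of a 2-substituted cyclopentanone leaves behind. The C5–C6 bond is then an aldol bond, and ring carbons C9–C12, oxygenated at C9 and C12, map onto a furan.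

## Retrosynthesis

**25 ⇒ 23 (C10–Cl).** The chlorine is removed first. Electrophilic chlorination of an enone is excluded by the C14 and C17 double bonds. Bringing the halogen in on the heterocycle that supplies C9–C12 would leave it on the β-carbon of the first-formed enone, a vinylogous acid chloride. Cutting C10–Cl and the C10=C11 unsaturation back to the α,β-epoxy ketone 23 lets chlorine enter as chloride. The forward step must open the epoxide at C10 and dehydrate chlorohydrin 24 without touching the C7 acetate; the gain in simplicity is small, the gain in compatibility large.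

**23 ⇒ 22 ⇒ 21 ⇒ 20 (C9=O and the epoxide oxygen).** No skeletal bond is cut. The C9 ketone is traced to a silyl-protected carbinol and the epoxide to the C10=C11 double bond. This keeps the β-acetoxy ketone out of the route until its last two steps and lets the C12 hydroxyl deliver the epoxide oxygen. The forward steps need a chemoselective epoxidation of the ring olefin beside two Z olefins, a buffered desilylation and a neutral oxidation.

**20 ⇒ 18 ⇒ 17 ⇒ 16 (three O–acetyl bonds and C1–OMe).** Triacetate and methyl ester are traced to the δ-lactone (C1/O5) and the acetonide (O6/O7), the forms in which these atoms arrive from the key step. Exchanging them only after all C–C bonds exist keeps acetates away from the organometallic steps. The C9 hydroxyl needs a silyl group to stay distinct from the three chain hydroxyls.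

**16 ⇒ 15 ⇒ 13 + 14, and 13 ⇒ 10 + 11 (C15–C16 and C12–C13).** The ω-chain is cut twice. A complete octadienyl metal would be an allyl metal and add with transposition. A propargylzinc reagent adds as an intact three-carbon unit, copper coupling with 14 gives the skipped diyne, and semi-hydrogenation gives both Z olefins at once. Cutting C12–C13 also removes the quaternary stereocentre: 10 is an enone with one neighbouring substituent, the C8 chain, and the forward addition must come anti to it.

**10 ⇒ 9 ⇒ 6 + 7 (C8–C9 and C8–C12).** Both ring bonds to C8 are cut, reducing the carbocycle to furan 7 and the chain aldehyde 6. Rearrangement of a 2-furylcarbinol puts the ketone at C12 and the hydroxyl at C9, the reverse of 25, and this is used on purpose: the C12 ketone takes up the ω-chain and the C9 carbinol becomes the ketone at the end. Mapping the furan directly onto the target would be shorter, but it would create C12 in the cationic step with no controlling neighbour and expose the ketone before the acetates are on. The forward step must choose the face of C8 under the influence of C7.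

**6 ⇒ 5 ⇒ 4 (oxidation level at C8, position of the acetal).** The aldehyde comes from primary alcohol 5, and 5 from 4 by moving the isopropylidene group from O7/O8 to O6/O7. No skeletal bond is cut. C8 is exposed without a protection sequence because the syn C6/C7 diol can form a trans-disubstituted dioxolane.

**4 ⇒ 3 (C5–O, key step).** The lactone C5–O bond is cut and C1 re-bonded to C5, so δ-lactone 4 becomes cyclopentanone 3. Cutting the acyl C–O bond instead would lead only to a hydroxy acid that still needs its C5 stereocentre. This cut turns the C5–O stereocentre into a C–C stereocentre α to a ketone, where an aldol reaction can set it, and reduces C1–C5 to cyclopentanone. The forward reaction must insert oxygen on the substituted side with retention at C5.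

**3 ⇒ 1 + 2 (C5–C6).** The aldol bond is cut to cyclopentanone 1 and (R)-glyceraldehyde acetonide 2, which brings C7 from the chiral pool and C8 at the alcohol level. The forward reaction must give the anti aldol with C6/C7 syn. That is the sense of L-proline catalysis but runs against the aldehyde's Felkin–Anh preference.

## Roads not taken

**Alternative 1:** The cut is the C11–C12 ring bond. In the forward sense SmI2 reduces the C12 ketone of keto-aldehyde A1 to a ketyl that adds to the C11 aldehyde, closing the cyclopentane as cis-11,12-diol A2 with C12 as in the target.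
- Merits: ring and quaternary carbinol form in one step under chelate control, and the conditions are neutral and compatible with ester, silyl ethers and the skipped diene.
- Weak points: A1 is a β,γ-unsaturated ketone with doubly activated C13 protons, an epimerisable C8 (A2 is indeed formed with C8 unsettled) and an oxygen β to the ketyl carbon. A2 is a saturated diol, so C9 oxidation, dehydration across C10–C11, chlorination of the enone beside the diene and exchange of three silyl ethers for acetates next to the ketone all remain.
- Comparison: for C12 this road is better than the chosen one, since the pinacol closure controls the carbinol in the ring-forming step, whereas the chosen plan relays it from C7 through C8 and depends on the facial bias of step 6. The chosen plan sets against this a ring born at the enone oxidation pattern (10), a defined answer to the chlorine (steps 13–16) and acetates in place before the ketone appears.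

**Alternative 2:** The cut is C9–C10. In the forward sense [Rh(dppe)]BF4 inserts into the aldehyde C–H bond of chloroalkynyl aldehyde A3 and the acyl rhodium hydride adds across C10≡C11, giving A4, the 12-O-triethylsilyl ether of the target.
- Merits: ring, ketone and vinyl chloride arise together, without base and with the acetates already in place; no separate chlorination is needed.
- Weak points: hydroacylation of 4-alkynals is established for carbon-substituted alkynes, but a 1-chloroalkyne offers low-valent rhodium a C–Cl bond for oxidative addition, and insertion with the acyl group on the chlorinated carbon is untested. The aldehyde sits on the epimerisable C8 with an acetate β to it, so decarbonylation, epimerisation and elimination compete. The cationic metal can bind the skipped diene. A3 needs C8 and the quaternary propargylic C12 set in an open chain.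
- Comparison: in step count after the chain is made and in the placing of chlorine this road is clearly better than the chosen one, which spends steps 13–16 on chlorine and ketone. The chosen plan sets against it that each step is an established reaction type on its substrate class and that C12 is set on a ring by addition anti to the C8 substituent.

**Alternative 3:** The cut is the C10=C11 double bond, traced to a six-membered sulfone. In the forward sense KOt-Bu deprotonates C11 of the 2,2-dichlorothiane 1,1-dioxide A5, displacement of one chloride gives a chloro-episulfone, and loss of SO2 contracts the ring to 1-chlorocyclopentene A6.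
- Merits: the position of the vinyl chloride is fixed by the substrate, no electrophilic chlorine meets the diene, and C8 and C12 are set before the contraction.
- Weak points: A5 must be built as a thiane with three stereocentres and dichlorinated at C10 only. The C11 carbanion has the C12 silyloxy group β to it and can expel it. KOt-Bu can isomerise the skipped diene. A6 still needs C9 oxidation and the exchange of three silyl ethers for acetates beside the ketone.
- Comparison: for the regiochemistry of chlorine this road is more secure than the epoxide opening of step 16. The chosen plan has the shorter way to the carbocycle (two bonds from furan 7 and aldehyde 6) and uses no strong base once the diene is present.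

Key step: step 2

## Route

Step 1
Reactants: 1 cyclopentanone; 2 (R)-2,2-dimethyl-1,3-dioxolane-4-carbaldehyde
Product: 3 (2S)-2-[(R)-[(4R)-2,2-dimethyl-1,3-dioxolan-4-yl](hydroxy)methyl]cyclopentan-1-one
Conditions: L-proline (30 mol %), 1 (5 equiv), DMSO, rt
Reagents that add atoms: none
Why: Proline-catalysed direct aldol reaction (enamine catalysis): the enamine of 1 should attack the re face of 2 in the hydrogen-bonded chair, setting C5 (S) and C6 (R) anti and so C6/C7 syn. The aldehyde's Felkin–Anh preference is opposed (mismatched pair), so catalyst control has to dominate and minor isomers are removed by chromatography.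

Step 2
Reactants: 3 (2S)-2-[(R)-[(4R)-2,2-dimethyl-1,3-dioxolan-4-yl](hydroxy)methyl]cyclopentan-1-one
Product: 4 (6S)-6-[(R)-[(4R)-2,2-dimethyl-1,3-dioxolan-4-yl](hydroxy)methyl]oxan-2-one
Conditions: mCPBA, NaHCO3 (buffer), CH2Cl2, 0 °C to rt
Reagents that add atoms: 3-chloroperbenzoic acid (mCPBA), `O=C(OO)c1cccc(Cl)c1`
Why: Baeyer–Villiger oxidation: the peracid adds to the ketone to give the Criegee adduct, and C5 migrates from C1 to oxygen antiperiplanar to the breaking O–O bond. The closest known reaction type is the peracid oxidation of 2-substituted and 2-(1-hydroxyalkyl)cyclopentanones to 6-substituted δ-lactones. The six-membered lactone is not closed by a cyclisation; it arises by ring expansion, a 1,2-shift that inserts oxygen between C1 and C5 of the five-membered ring. No stereocentre is created: C5 migrates with retention, so the configuration set in step 1 becomes that of the C5–O bond, and C6 and C7 are spectators. The selectivity needed is regiochemical (C5 against the C2 methylene) and is secured by the higher migratory aptitude of the secondary, branched C5, although the oxygen on C6 lowers that preference somewhat. The bicarbonate buffer protects the acetal from 3-chlorobenzoic acid, and the absence of base avoids retro-aldol cleavage or epimerisation at C5 before migration.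

Step 3
Reactants: 4 (6S)-6-[(R)-[(4R)-2,2-dimethyl-1,3-dioxolan-4-yl](hydroxy)methyl]oxan-2-one
Product: 5 (6S)-6-[(4R,5R)-5-(hydroxymethyl)-2,2-dimethyl-1,3-dioxolan-4-yl]oxan-2-one
Conditions: camphorsulfonic acid (cat.), acetone, rt, equilibration; recovered 4 recycled
Reagents that add atoms: none
Why: Acid-catalysed acetal migration under thermodynamic control: the terminal dioxolane should equilibrate towards the trans-4,5-disubstituted dioxolane that the syn C6/C7 diol can form. This frees the C8 hydroxyl without a protection sequence; the lactone fixes O5, so only these two acetals compete.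

Step 4
Reactants: 5 (6S)-6-[(4R,5R)-5-(hydroxymethyl)-2,2-dimethyl-1,3-dioxolan-4-yl]oxan-2-one
Product: 6 (4S,5R)-2,2-dimethyl-5-[(2S)-6-oxooxan-2-yl]-1,3-dioxolane-4-carbaldehyde
Conditions: Dess–Martin periodinane, NaHCO3, CH2Cl2, 0 °C to rt
Reagents that add atoms: none
Why: Dess–Martin oxidation of a primary alcohol under buffered, non-epimerising conditions. The α-alkoxy aldehyde on a trans-dioxolane is configurationally robust and is used crude.

Step 5
Reactants: 6 (4S,5R)-2,2-dimethyl-5-[(2S)-6-oxooxan-2-yl]-1,3-dioxolane-4-carbaldehyde; 7 furan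
Product: 9 (6S)-6-[(4R,5R)-5-[furan-2-yl(hydroxy)methyl]-2,2-dimethyl-1,3-dioxolan-4-yl]oxan-2-one (both C8 epimers), via 2-furyllithium 8 (not isolated)
Conditions: 7, n-BuLi, THF, 0 °C; then 6, −78 °C; H2O
Reagents that add atoms: none
Why: 1,2-Addition of a heteroaryllithium to an aldehyde; at −78 °C with a slight excess of reagent the aldehyde should react well before the δ-lactone. The configuration of the new carbinol is irrelevant because C8 is ionised in step 6.

Step 6
Reactants: 9 (6S)-6-[(4R,5R)-5-[furan-2-yl(hydroxy)methyl]-2,2-dimethyl-1,3-dioxolan-4-yl]oxan-2-one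
Product: 10 (4S,5S)-5-[(4R,5R)-2,2-dimethyl-5-[(2S)-6-oxooxan-2-yl]-1,3-dioxolan-4-yl]-4-hydroxycyclopent-2-en-1-one
Conditions: Dy(OTf)3 (10 mol %), t-BuOH/H2O (5:1), 80 °C
Reagents that add atoms: water, `O`
Why: Piancatelli rearrangement: ionisation at C8, addition of water to the free furan α-carbon, ring opening and conrotatory 4π closure of the hydroxypentadienyl cation, with both terminal substituents turning outward, give the 4-hydroxy-5-substituted cyclopent-2-enone with the C9 hydroxyl and the C8 chain trans. The ring sense is decided at C8 by C7: with C7–H in the plane of the cation (allylic strain) the new C8–C9 bond is expected to form anti to the C7–O bond, which is the C8 configuration of 25; the other ring diastereomer is removed by chromatography. The ketone of 10 is C12 and the carbinol is C9, as the plan requires.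

Step 7
Reactants: 10 (4S,5S)-5-[(4R,5R)-2,2-dimethyl-5-[(2S)-6-oxooxan-2-yl]-1,3-dioxolan-4-yl]-4-hydroxycyclopent-2-en-1-one; 11 3-bromoprop-1-yne
Product: 13 (6S)-6-[(4R,5R)-5-[(1S,2S,5S)-2,5-dihydroxy-2-(prop-2-yn-1-yl)cyclopent-3-en-1-yl]-2,2-dimethyl-1,3-dioxolan-4-yl]oxan-2-one, via allenylzinc bromide 12 (not isolated)
Conditions: Zn dust, THF/sat. aq. NH4Cl, 0 °C to rt
Reagents that add atoms: none
Why: Barbier propargylation: the allenylzinc reagent adds 1,2 to the enone carbonyl with propargyl–allenyl transposition, giving the homopropargylic tertiary alcohol. Attack anti to the adjacent C8 side chain should place the new chain trans to it, which is the C12 configuration of 25. The near-neutral aqueous medium spares lactone, acetal and the base-sensitive hydroxy enone.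

Step 8
Reactants: 13 (6S)-6-[(4R,5R)-5-[(1S,2S,5S)-2,5-dihydroxy-2-(prop-2-yn-1-yl)cyclopent-3-en-1-yl]-2,2-dimethyl-1,3-dioxolan-4-yl]oxan-2-one; 14 1-bromopent-2-yne
Product: 15 (6S)-6-[(4R,5R)-5-[(1S,2S,5S)-2,5-dihydroxy-2-(octa-2,5-diyn-1-yl)cyclopent-3-en-1-yl]-2,2-dimethyl-1,3-dioxolan-4-yl]oxan-2-one
Conditions: CuI, Cs2CO3, DMF, rt
Reagents that add atoms: none
Why: Copper-mediated coupling of a terminal alkyne with a propargylic bromide, the standard entry to skipped diynes. Carbonate in DMF should leave lactone, acetal and the free hydroxyls untouched.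

Step 9
Reactants: 15 (6S)-6-[(4R,5R)-5-[(1S,2S,5S)-2,5-dihydroxy-2-(octa-2,5-diyn-1-yl)cyclopent-3-en-1-yl]-2,2-dimethyl-1,3-dioxolan-4-yl]oxan-2-one
Product: 16 (6S)-6-[(4R,5R)-5-[(1S,2S,5S)-2,5-dihydroxy-2-[(2Z,5Z)-octa-2,5-dien-1-yl]cyclopent-3-en-1-yl]-2,2-dimethyl-1,3-dioxolan-4-yl]oxan-2-one
Conditions: H2 (1 atm), Pd/CaCO3 poisoned with Pb(OAc)2 (Lindlar catalyst), quinoline, EtOAc, rt
Reagents that add atoms: none
Why: Lindlar semi-hydrogenation: syn addition of hydrogen converts both triple bonds into Z double bonds; the reaction is stopped after two equivalents. The ring olefin is not expected to be reduced on the poisoned catalyst.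

Step 10
Reactants: 16 (6S)-6-[(4R,5R)-5-[(1S,2S,5S)-2,5-dihydroxy-2-[(2Z,5Z)-octa-2,5-dien-1-yl]cyclopent-3-en-1-yl]-2,2-dimethyl-1,3-dioxolan-4-yl]oxan-2-one
Product: 17 C9 tert-butyldiphenylsilyl ether of 16 (tertiary C12 hydroxyl free)
Conditions: TBDPSCl, imidazole, DMF, rt
Reagents that add atoms: tert-butyl(chloro)diphenylsilane, `CC(C)(C)[Si](Cl)(c1ccccc1)c1ccccc1`
Why: Selective silylation of the secondary allylic C9 hydroxyl; the tertiary C12 hydroxyl does not react. The acid-stable silyl group keeps C9 distinct from the three chain hydroxyls that are to be acetylated.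

Step 11
Reactants: 17 C9 tert-butyldiphenylsilyl ether of 16
Product: 18 6,7-diol of 17 (isopropylidene group removed; lactone, silyl ether and C12 hydroxyl unchanged)
Conditions: AcOH/H2O (4:1), 40 °C
Reagents that add atoms: none
Why: Acid hydrolysis of the isopropylidene acetal; lactone, diphenyl-tert-butylsilyl ether and Z olefins should survive aqueous acetic acid. The temperature is kept low for the sake of the tertiary allylic alcohol.

Step 12
Reactants: 18 6,7-diol of 17
Product: 20 methyl (5S,6R,7R)-5,6,7-triacetoxyheptanoate carrying at C7 the ring of 17 (C9 silyl ether and C12 hydroxyl unchanged), via tetraol methyl ester 19 (not isolated)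
Conditions: K2CO3 (0.2 equiv), MeOH, 0 °C; evaporate; Ac2O, pyridine, 4-(dimethylamino)pyridine (cat.), CH2Cl2, 0 °C to rt
Reagents that add atoms: methanol, `CO`; acetic anhydride, `CC(=O)OC(C)=O`
Why: Base-catalysed transesterification opens the δ-lactone to the methyl ester and frees the C5 hydroxyl. Immediate acetylation traps the hydroxy ester before it can relactonise and esterifies the three secondary hydroxyls; the tertiary C12 hydroxyl is inert under these conditions and no ketone is present yet.

Step 13
Reactants: 20 methyl (5S,6R,7R)-5,6,7-triacetoxyheptanoate carrying at C7 the ring of 17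
Product: 21 10,11-epoxide of 20, epoxide oxygen cis to the C12 hydroxyl and trans to the C9 silyl ether
Conditions: VO(acac)2 (5 mol %), t-BuOOH, CH2Cl2, 0 °C to rt
Reagents that add atoms: tert-butyl hydroperoxide, `CC(C)(C)OO`
Why: Hydroxyl-directed vanadium-catalysed epoxidation: the tertiary allylic C12 hydroxyl delivers oxygen to C10=C11 on its own face, which is also the face away from the bulky C9 silyl ether. The Z olefins of the chain are not allylic alcohols and should react much more slowly; the epoxide configuration is erased in step 16.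

Step 14
Reactants: 21 10,11-epoxide of 20
Product: 22 C9 alcohol of 21 (silyl group removed)
Conditions: Bu4NF, AcOH, THF, rt
Reagents that add atoms: none
Why: Fluoride desilylation buffered with acetic acid, so that neither acetyl migration nor epoxide (Payne) migration is triggered by a free alkoxide.

Step 15
Reactants: 22 C9 alcohol of 21
Product: 23 α,β-epoxy ketone (C9 ketone, 10,11-epoxide, C12 hydroxyl, triacetate methyl ester)
Conditions: Dess–Martin periodinane, NaHCO3, CH2Cl2, 0 °C
Reagents that add atoms: none
Why: Dess–Martin oxidation of the secondary epoxy alcohol under neutral conditions. The β-acetoxy ketone formed here meets no base.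

Step 16
Reactants: 23 α,β-epoxy ketone
Product: 25 methyl (5S,6R,7R)-5,6,7-triacetoxy-7-[(1S,5R)-3-chloro-5-hydroxy-5-[(2Z,5Z)-octa-2,5-dien-1-yl]-2-oxocyclopent-3-en-1-yl]heptanoate (the target), via chlorohydrin 24 (not isolated)
Conditions: HCl (anhydrous, in EtOAc), CH2Cl2, 0 °C
Reagents that add atoms: hydrogen chloride, `Cl`
Why: Conversion of an α,β-epoxy ketone into an α-chloro enone: chloride opens the protonated epoxide at the α-carbon C10 (SN2), and the β-hydroxyl at C11 is lost through the enol. Chlorine enters as chloride, so the skipped diene is not touched; C8 keeps its configuration, which is also the thermodynamically preferred one with the two ring substituents trans.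

## Compound list

1 | cyclopentanone | `O=C1CCCC1` | starting material
2 | (R)-2,2-dimethyl-1,3-dioxolane-4-carbaldehyde | `O=C[C@H]1COC(C)(C)O1` | starting material
3 | (2S)-2-[(R)-[(4R)-2,2-dimethyl-1,3-dioxolan-4-yl](hydroxy)methyl]cyclopentan-1-one | `O=C1CCC[C@H]1[C@@H](O)[C@H]2COC(C)(C)O2` | intermediate
4 | (6S)-6-[(R)-[(4R)-2,2-dimethyl-1,3-dioxolan-4-yl](hydroxy)methyl]oxan-2-one | `O=C1CCC[C@H](O1)[C@@H](O)[C@H]2COC(C)(C)O2` | intermediate
5 | (6S)-6-[(4R,5R)-5-(hydroxymethyl)-2,2-dimethyl-1,3-dioxolan-4-yl]oxan-2-one | `O=C1CCC[C@H](O1)[C@H]2OC(C)(C)O[C@@H]2CO` | intermediate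
6 | (4S,5R)-2,2-dimethyl-5-[(2S)-6-oxooxan-2-yl]-1,3-dioxolane-4-carbaldehyde | `O=C1CCC[C@H](O1)[C@H]2OC(C)(C)O[C@@H]2C=O` | intermediate
7 | furan | `c1ccoc1` | starting material
8 | 2-furyllithium | `[Li]c1ccco1` | intermediate
9 | (6S)-6-[(4R,5R)-5-[furan-2-yl(hydroxy)methyl]-2,2-dimethyl-1,3-dioxolan-4-yl]oxan-2-one, both C8 epimers | `O=C1CCC[C@H](O1)[C@H]2OC(C)(C)O[C@@H]2C(O)c3ccco3` | intermediate
10 | (4S,5S)-5-[(4R,5R)-2,2-dimethyl-5-[(2S)-6-oxooxan-2-yl]-1,3-dioxolan-4-yl]-4-hydroxycyclopent-2-en-1-one (C9 hydroxyl trans to the C8 chain) | `O=C1CCC[C@H](O1)[C@H]2OC(C)(C)O[C@@H]2[C@H]3C(=O)C=C[C@@H]3O` | intermediate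
11 | 3-bromoprop-1-yne (propargyl bromide) | `C#CCBr` | starting material
12 | allenylzinc bromide (propa-1,2-dienylzinc bromide) | `C=C=C[Zn]Br` | intermediate
13 | (6S)-6-[(4R,5R)-5-[(1S,2S,5S)-2,5-dihydroxy-2-(prop-2-yn-1-yl)cyclopent-3-en-1-yl]-2,2-dimethyl-1,3-dioxolan-4-yl]oxan-2-one | `O=C1CCC[C@H](O1)[C@H]2OC(C)(C)O[C@@H]2[C@H]3[C@](O)(CC#C)C=C[C@@H]3O` | intermediate
14 | 1-bromopent-2-yne | `CCC#CCBr` | starting material
15 | (6S)-6-[(4R,5R)-5-[(1S,2S,5S)-2,5-dihydroxy-2-(octa-2,5-diyn-1-yl)cyclopent-3-en-1-yl]-2,2-dimethyl-1,3-dioxolan-4-yl]oxan-2-one | `O=C1CCC[C@H](O1)[C@H]2OC(C)(C)O[C@@H]2[C@H]3[C@](O)(CC#CCC#CCC)C=C[C@@H]3O` | intermediate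
16 | (6S)-6-[(4R,5R)-5-[(1S,2S,5S)-2,5-dihydroxy-2-[(2Z,5Z)-octa-2,5-dien-1-yl]cyclopent-3-en-1-yl]-2,2-dimethyl-1,3-dioxolan-4-yl]oxan-2-one | `O=C1CCC[C@H](O1)[C@H]2OC(C)(C)O[C@@H]2[C@H]3[C@](O)(C/C=C\C/C=C\CC)C=C[C@@H]3O` | intermediate
17 | C9 tert-butyldiphenylsilyl ether of 16 | `O=C1CCC[C@H](O1)[C@H]2OC(C)(C)O[C@@H]2[C@H]3[C@](O)(C/C=C\C/C=C\CC)C=C[C@@H]3O[Si](c4ccccc4)(c5ccccc5)C(C)(C)C` | intermediate
18 | 6,7-diol of 17 (δ-lactone, C9 silyl ether, C12 hydroxyl) | `O=C1CCC[C@H](O1)[C@@H](O)[C@H](O)[C@H]2[C@](O)(C/C=C\C/C=C\CC)C=C[C@@H]2O[Si](c3ccccc3)(c4ccccc4)C(C)(C)C` | intermediate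
19 | tetraol methyl ester (C5, C6, C7 and C12 hydroxyls free, C9 silyl ether) | `COC(=O)CCC[C@H](O)[C@@H](O)[C@H](O)[C@H]1[C@](O)(C/C=C\C/C=C\CC)C=C[C@@H]1O[Si](c2ccccc2)(c3ccccc3)C(C)(C)C` | intermediate
20 | methyl (5S,6R,7R)-5,6,7-triacetoxyheptanoate carrying at C7 the ring of 17 (C9 silyl ether, C12 hydroxyl) | `COC(=O)CCC[C@H](OC(C)=O)[C@@H](OC(C)=O)[C@H](OC(C)=O)[C@H]1[C@](O)(C/C=C\C/C=C\CC)C=C[C@@H]1O[Si](c2ccccc2)(c3ccccc3)C(C)(C)C` | intermediate
21 | 10,11-epoxide of 20, epoxide oxygen cis to the C12 hydroxyl | `COC(=O)CCC[C@H](OC(C)=O)[C@@H](OC(C)=O)[C@H](OC(C)=O)[C@H]1[C@](O)(C/C=C\C/C=C\CC)[C@H]2O[C@H]2[C@@H]1O[Si](c3ccccc3)(c4ccccc4)C(C)(C)C` | intermediate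
22 | C9 alcohol of 21 | `COC(=O)CCC[C@H](OC(C)=O)[C@@H](OC(C)=O)[C@H](OC(C)=O)[C@H]1[C@](O)(C/C=C\C/C=C\CC)[C@H]2O[C@H]2[C@@H]1O` | intermediate
23 | α,β-epoxy ketone (C9 ketone, 10,11-epoxide) | `COC(=O)CCC[C@H](OC(C)=O)[C@@H](OC(C)=O)[C@H](OC(C)=O)[C@H]1[C@](O)(C/C=C\C/C=C\CC)[C@H]2O[C@H]2C1=O` | intermediate
24 | chlorohydrin (C10 chloride trans to the C11 hydroxyl, C9 ketone) | `COC(=O)CCC[C@H](OC(C)=O)[C@@H](OC(C)=O)[C@H](OC(C)=O)[C@H]1[C@](O)(C/C=C\C/C=C\CC)[C@@H](O)[C@H](Cl)C1=O` | intermediate
25 | methyl (5S,6R,7R)-5,6,7-triacetoxy-7-[(1S,5R)-3-chloro-5-hydroxy-5-[(2Z,5Z)-octa-2,5-dien-1-yl]-2-oxocyclopent-3-en-1-yl]heptanoate | `CC/C=C\C/C=C\C[C@]1(O)C=C(Cl)C(=O)[C@H]1[C@@H](OC(C)=O)[C@H](OC(C)=O)[C@H](CCCC(=O)OC)OC(C)=O` | target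

## Step count and least certain steps

Total step count: 16. Longest linear sequence: 16 steps (1 and 2 to 25); 7, 11 and 14 are purchased and enter directly.

**Step 2 (key step).** What may go wrong: migration of the C2 methylene in competition with C5, because the oxygen on C6 lowers the migratory aptitude of C5 and the free hydroxyl can tie up the peracid; also loss of the terminal acetal if the medium turns acidic. The fallback moves the oxygen insertion onto a substrate without the free hydroxyl. It sets out from 3: silylation (Et3SiCl, imidazole, CH2Cl2) gives the C6 triethylsilyl ether F1, the same buffered peracid oxidation gives the lactone silyl ether F2, and Bu4NF/AcOH in THF returns 4.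

**Step 1.** What may go wrong: poor facial selectivity at the aldehyde carbon (C6), because catalyst control and the Felkin–Anh preference of 2 are opposed and because cyclopentanone is a less anti-selective donor than six-membered ketones. The fallback corrects C6 after the key step instead of selecting it in the aldol. It sets out from 3 as its mixture with the C6-epimeric adduct F3. Step 2 on the mixture gives 4 with the C6-epimeric lactone F4. Dess–Martin oxidation converts both into the single keto lactone F5, and LiBH(s-Bu)3 in THF at −78 °C should add hydride anti to both flanking C–O bonds (Felkin–Anh from C5 and from C7, which reinforce because O5 and O7 are syn), giving the all-syn alcohol 4, where the route is rejoined.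

**Step 3.** What may go wrong: an acetal equilibrium that does not favour the internal dioxolane enough, or slow migration with partial loss of the acetal. The fallback fixes the position of the acetal by protection instead of equilibrium. It sets out from 4: AcOH/H2O gives the triol lactone F6, TBDPSCl/imidazole silylates the primary hydroxyl to give the primary silyl ether F7, 2,2-dimethoxypropane with pyridinium p-toluenesulfonate closes the only free diol to the 6,7-acetonide silyl ether F8, and Bu4NF returns 5.

**Step 6.** What may go wrong: poor facial selectivity at C8, giving the two trans hydroxy enones of opposite ring sense, together with slow ionisation caused by the oxygen β to the cation and partial loss of the acetal. The fallback takes the ring configuration from the chiral pool and forms C7–C8 by an aldol reaction. It sets out from 4 and returns at 10.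
- t-BuMe2SiOTf/2,6-lutidine gives the C6 silyl ether F9.
- AcOH/H2O cleaves the terminal acetal to the diol F10.
- NaIO4 gives the C7 aldehyde F11.
- The lithium enolate of (R)-4-(tert-butyldimethylsilyloxy)cyclopent-2-en-1-one F12 (LiN(i-Pr)2, THF, −78 °C) adds to F11 to give the aldol adduct F13.
- Aqueous HF in MeCN gives the triol F14, and 2,2-dimethoxypropane with pyridinium p-toluenesulfonate closes the 6,7-acetonide to 10.

In F13, C9 is bought, C8 is set trans to the silyloxy group, and C7 is set by the chair transition state of the ring enolate (anti aldol). The price is that C7 is made a second time and that the Felkin–Anh bias of F11 is opposed.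

**Step 16.** What may go wrong: acid-promoted loss of the C7 acetate through enolisation towards C8, and incomplete dehydration of the chlorohydrin. The fallback separates opening and elimination and replaces acid-driven dehydration by activation of the C11 hydroxyl. It sets out from 23: LiCl/AcOH in THF at 0 °C gives chlorohydrin 24, which is isolated. MsCl with 2,4,6-collidine at −20 °C converts the secondary C11 hydroxyl into the mesylate F15, the tertiary C12 hydroxyl being inert. F15 should eliminate under the same weak base through the more acidic, chlorine-bearing C10–H to give 25.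

## Further compounds

F1 | step 2 | C6 triethylsilyl ether of 3 | `O=C1CCC[C@H]1[C@@H](O[Si](CC)(CC)CC)[C@H]2COC(C)(C)O2`
F2 | step 2 | C6 triethylsilyl ether of 4 | `O=C1CCC[C@H](O1)[C@@H](O[Si](CC)(CC)CC)[C@H]2COC(C)(C)O2`
F3 | step 1 | C6 epimer of 3, (2S)-2-[(S)-[(4R)-2,2-dimethyl-1,3-dioxolan-4-yl](hydroxy)methyl]cyclopentan-1-one | `O=C1CCC[C@H]1[C@H](O)[C@H]2COC(C)(C)O2`
F4 | step 1 | C6 epimer of 4, (6S)-6-[(S)-[(4R)-2,2-dimethyl-1,3-dioxolan-4-yl](hydroxy)methyl]oxan-2-one | `O=C1CCC[C@H](O1)[C@H](O)[C@H]2COC(C)(C)O2`
F5 | step 1 | (6S)-6-[(4R)-2,2-dimethyl-1,3-dioxolane-4-carbonyl]oxan-2-one | `O=C1CCC[C@H](O1)C(=O)[C@H]2COC(C)(C)O2`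
F6 | step 3 | triol lactone (4 without the isopropylidene group) | `O=C1CCC[C@H](O1)[C@@H](O)[C@H](O)CO`
F7 | step 3 | C8 tert-butyldiphenylsilyl ether of F6 | `O=C1CCC[C@H](O1)[C@@H](O)[C@H](O)CO[Si](c2ccccc2)(c3ccccc3)C(C)(C)C`
F8 | step 3 | C8 tert-butyldiphenylsilyl ether of 5 | `O=C1CCC[C@H](O1)[C@H]2OC(C)(C)O[C@@H]2CO[Si](c3ccccc3)(c4ccccc4)C(C)(C)C`
F9 | step 6 | C6 tert-butyldimethylsilyl ether of 4 | `O=C1CCC[C@H](O1)[C@@H](O[Si](C)(C)C(C)(C)C)[C@H]2COC(C)(C)O2`
F10 | step 6 | 7,8-diol of F9 | `O=C1CCC[C@H](O1)[C@@H](O[Si](C)(C)C(C)(C)C)[C@H](O)CO`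
F11 | step 6 | (2R)-2-(tert-butyldimethylsilyloxy)-2-[(2S)-6-oxooxan-2-yl]acetaldehyde | `O=C1CCC[C@H](O1)[C@@H](O[Si](C)(C)C(C)(C)C)C=O`
F12 | step 6 | (R)-4-(tert-butyldimethylsilyloxy)cyclopent-2-en-1-one | `O=C1C=C[C@H](O[Si](C)(C)C(C)(C)C)C1`
F13 | step 6 | aldol adduct (C7 hydroxyl free, C6 and C9 tert-butyldimethylsilyl ethers, ring as in 10) | `O=C1CCC[C@H](O1)[C@@H](O[Si](C)(C)C(C)(C)C)[C@H](O)[C@H]2C(=O)C=C[C@@H]2O[Si](C)(C)C(C)(C)C`
F14 | step 6 | triol (10 without the isopropylidene group) | `O=C1CCC[C@H](O1)[C@@H](O)[C@H](O)[C@H]2C(=O)C=C[C@@H]2O`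
F15 | step 16 | C11 methanesulfonate of 24 | `COC(=O)CCC[C@H](OC(C)=O)[C@@H](OC(C)=O)[C@H](OC(C)=O)[C@H]1[C@](O)(C/C=C\C/C=C\CC)[C@@H](OS(C)(=O)=O)[C@H](Cl)C1=O`
A1 | alternative 1 | keto-aldehyde (C12 ketone, C11 aldehyde, C9 triethylsilyl ether, C5–C7 tert-butyldimethylsilyl ethers) | `CC/C=C\C/C=C\CC(=O)C(C(CC=O)O[Si](CC)(CC)CC)[C@@H](O[Si](C)(C)C(C)(C)C)[C@H](O[Si](C)(C)C(C)(C)C)[C@H](CCCC(=O)OC)O[Si](C)(C)C(C)(C)C`
A2 | alternative 1 | cyclopentane cis-11,12-diol | `CC/C=C\C/C=C\C[C@]1(O)[C@@H](O)CC(O[Si](CC)(CC)CC)[C@@H]1[C@@H](O[Si](C)(C)C(C)(C)C)[C@H](O[Si](C)(C)C(C)(C)C)[C@H](CCCC(=O)OC)O[Si](C)(C)C(C)(C)C`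
A3 | alternative 2 | chloroalkynyl aldehyde (C9 aldehyde, C10≡C11 chloroalkyne, C12 triethylsilyl ether) | `CC/C=C\C/C=C\C[C@](O[Si](CC)(CC)CC)(C#CCl)[C@@H](C=O)[C@@H](OC(C)=O)[C@H](OC(C)=O)[C@H](CCCC(=O)OC)OC(C)=O`
A4 | alternative 2 | 12-O-triethylsilyl ether of the target | `CC/C=C\C/C=C\C[C@]1(O[Si](CC)(CC)CC)C=C(Cl)C(=O)[C@H]1[C@@H](OC(C)=O)[C@H](OC(C)=O)[C@H](CCCC(=O)OC)OC(C)=O`
A5 | alternative 3 | 2,2-dichlorothiane 1,1-dioxide (sulfur between C10 and C11) | `CC/C=C\C/C=C\C[C@]1(O[Si](CC)(CC)CC)CS(=O)(=O)C(Cl)(Cl)C(O[Si](CC)(CC)CC)[C@H]1[C@@H](O[Si](C)(C)C(C)(C)C)[C@H](O[Si](C)(C)C(C)(C)C)[C@H](CCCC(=O)OC)O[Si](C)(C)C(C)(C)C`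
A6 | alternative 3 | 1-chlorocyclopentene with C9 and C12 triethylsilyl ethers | `CC/C=C\C/C=C\C[C@]1(O[Si](CC)(CC)CC)C=C(Cl)C(O[Si](CC)(CC)CC)[C@H]1[C@@H](O[Si](C)(C)C(C)(C)C)[C@H](O[Si](C)(C)C(C)(C)C)[C@H](CCCC(=O)OC)O[Si](C)(C)C(C)(C)C`
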